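## Retrosynthetic overview

1. Late steps (O9 desilylation, C15 allylic oxidation, O6 angeloylation, C11=C13 methylenation, alkyne to vinyl, C6 oxidation/reduction) lead back to a bicyclic hydroxy lactone carrying a C10 ethynyl group, a C5 isopropenyl group and a saturated lactone.
2. Key disconnection: C8–C9 and C5–C6 together, a formal [3+3] union of (R)-2-ethynyl-2,4-dimethylpent-3-enal (C9, C10, C5 with C14, C1–C2, C4, C3, C15) and 5-(triethylsilyloxy)furan-3-carbaldehyde (C6, C7, C8 with C11, C12), run in one flask as vinylogous Mukaiyama aldol, conjugate reduction and carbonyl-ene cyclisation.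
3. Enabling feature: the O-bearing lactone carbon C8 lies γ to the lactone carbonyl C12 (C12–C11–C7–C8), so the γ-lactone ring can be brought in as a 2-silyloxyfuran that is nucleophilic at C8; the carbinol C6 between C7 and C5, with C5 carrying C4(=C3)–C15, is the retron of a carbonyl-ene reaction between a formyl group on C7 and a 2-methylprop-1-enyl group on C10.
4. Ring order: γ-lactone ring first (as a furan made from dihydroxyacetone), cyclohexane ring C5–C10 second, closed in the key step and trans-fused to the lactone.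
5. The aldehyde fragment comes from (Z)-3-methylpent-2-en-4-yn-1-ol by asymmetric epoxidation and epoxy silyl ether rearrangement (sets C10); the ethynyl group is the masked C10 vinyl group.

Key step: step 10

Remark: positions follow the elemane skeleton (ring C5–C10; C1–C2 unit and C14 methyl on C10; C4 with C3 and C15 on C5; C11, C12, C13 on C7); α is the ring face of the C1–C2 unit at C10, β the face of the C14 methyl group.

## Route

Step 1
Reactants: 1 (Z)-3-methylpent-2-en-4-yn-1-ol
Product: 2 [(2S,3R)-3-ethynyl-3-methyloxiran-2-yl]methanol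
Conditions: Ti(Oi-Pr)4 (cat.), L-(+)-diisopropyl tartrate (cat.), t-BuOOH, 4 Å molecular sieves, CH2Cl2, −20 °C
Reagents that add atoms: tert-butyl hydroperoxide CC(C)(C)OO
Why: Sharpless asymmetric epoxidation of a 3,3-disubstituted (Z)-allylic alcohol; with L-(+)-tartrate the oxygen should go to the face that gives the (2S,3R)-epoxide (the sense known for nerol-type substrates), and the alkyne is inert.

Step 2
Reactants: 2 [(2S,3R)-3-ethynyl-3-methyloxiran-2-yl]methanol
Product: 3 tert-butyl{[(2S,3R)-3-ethynyl-3-methyloxiran-2-yl]methoxy}dimethylsilane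
Conditions: t-BuMe2SiCl, imidazole, CH2Cl2, 0 °C to rt
Reagents that add atoms: tert-butyldimethylsilyl chloride CC(C)(C)[Si](C)(C)Cl
Why: Standard silylation of the primary alcohol; the siloxymethyl group is the one that migrates in step 3.

Step 3
Reactants: 3 tert-butyl{[(2S,3R)-3-ethynyl-3-methyloxiran-2-yl]methoxy}dimethylsilane
Product: 4 (2R)-2-{[tert-butyl(dimethyl)silyl]oxymethyl}-2-methylbut-3-ynal
Conditions: MeAl(OAr)2 (Ar = 4-bromo-2,6-di-tert-butylphenyl; 20 mol%), CH2Cl2, −78 to −20 °C
Reagents that add atoms: none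
Why: Lewis acid-catalysed rearrangement of an epoxy silyl ether to a β-siloxy aldehyde (semipinacol type): the bulky aluminium phenoxide opens the epoxide at the tertiary propargylic carbon and the siloxymethyl group shifts anti to the breaking C–O bond, so the epoxide configuration is carried with inversion into the (R)-quaternary centre (future C10).

Step 4
Reactants: 4 (2R)-2-{[tert-butyl(dimethyl)silyl]oxymethyl}-2-methylbut-3-ynal
Product: 5 tert-butyl{[(2R)-2-ethynyl-2,4-dimethylpent-3-en-1-yl]oxy}dimethylsilane
Conditions: i-PrPPh3 I (2.5 equiv), n-BuLi, THF, 0 °C; then 4, 0 °C to reflux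
Reagents that add atoms: isopropyltriphenylphosphonium iodide CC(C)[P+](c1ccccc1)(c1ccccc1)c1ccccc1.[I-]
Why: Wittig olefination with the non-stabilised isopropylidene ylide installs the 2-methylprop-1-enyl group (future C5, C4, C3, C15); the aldehyde has no α-hydrogen, so the quaternary centre cannot epimerise, and excess ylide covers partial deprotonation of the alkyne.

Step 5
Reactants: 5 tert-butyl{[(2R)-2-ethynyl-2,4-dimethylpent-3-en-1-yl]oxy}dimethylsilane
Product: 6 (2R)-2-ethynyl-2,4-dimethylpent-3-en-1-ol
Conditions: HF·pyridine, THF, 0 °C to rt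
Reagents that add atoms: none
Why: Fluoride cleavage of the primary silyl ether (desilylation); the alkyne and the trisubstituted alkene are untouched.

Step 6
Reactants: 6 (2R)-2-ethynyl-2,4-dimethylpent-3-en-1-ol
Product: 7 (2R)-2-ethynyl-2,4-dimethylpent-3-enal
Conditions: Dess–Martin periodinane, CH2Cl2, 0 °C to rt
Reagents that add atoms: none
Why: Dess–Martin oxidation under neutral conditions to the non-enolisable α-quaternary aldehyde (future C9).

Step 7
Reactants: 8 1,3-dihydroxyacetone (sold as its dimer), 9 ethyl (triphenyl-λ5-phosphanylidene)acetate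
Product: 11 4-(hydroxymethyl)furan-2(5H)-one, via hydroxy ester 10 (not isolated)
Conditions: CH2Cl2, rt
Reagents that add atoms: none
Why: Wittig olefination of the ketone; the hydroxymethyl group cis to the ester should lactonise spontaneously to the butenolide, and the other one remains as the future C6.

Step 8
Reactants: 11 4-(hydroxymethyl)furan-2(5H)-one
Product: 12 5-oxo-2,5-dihydrofuran-3-carbaldehyde
Conditions: Dess–Martin periodinane, CH2Cl2, 0 °C
Reagents that add atoms: none
Why: Dess–Martin oxidation of the allylic primary alcohol; the formylbutenolide is used at once because its ring CH2 is acidic.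

Step 9
Reactants: 12 5-oxo-2,5-dihydrofuran-3-carbaldehyde
Product: 13 5-(triethylsilyloxy)furan-3-carbaldehyde
Conditions: Et3SiOTf, Et3N, CH2Cl2, −78 to 0 °C
Reagents that add atoms: triethylsilyl trifluoromethanesulfonate CC[Si](CC)(CC)OS(=O)(=O)C(F)(F)F
Why: Soft enolisation (amine plus silyl triflate) of the butenolide gives the aromatic 2-silyloxyfuran, in which the formyl group is conjugated to two oxygen donors and is a poor electrophile.

Step 10
Reactants: 7 (2R)-2-ethynyl-2,4-dimethylpent-3-enal, 13 5-(triethylsilyloxy)furan-3-carbaldehyde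
Product: 16 6α-hydroxy-9α-(triethylsilyloxy)-5αH,7αH,8βH-elem-3-en-1-yn-12,8-olide, via formylbutenolide aldol adduct 14 (not isolated), via trans-lactone aldehyde 15 (not isolated)
Conditions: Bu4N[Ph3SiF2] (5 mol%), CH2Cl2, −78 °C; then Hantzsch ester (diethyl 2,6-dimethyl-1,4-dihydropyridine-3,5-dicarboxylate), dibenzylammonium trifluoroacetate (20 mol%), −78 °C to rt; then Me2AlCl (3 equiv), −78 to 0 °C
Reagents that add atoms: none
Why: Proposed new method: a fluoride-initiated vinylogous Mukaiyama aldol addition of the furanolate from 13 through C8 (the furan carbon γ to the future lactone carbonyl C12) to aldehyde 7 makes C8–C9 and passes the silyl group to O9, which turns the dormant furan formyl group (C6) into an electron-poor 3-formylbutenolide; iminium-catalysed Hantzsch ester transfer hydrogenation then saturates C7=C11, and Me2AlCl triggers a carbonyl-ene reaction of C6=O with the 2-methylprop-1-enyl group that makes C5–C6 and the isopropenyl unit. The closest known reactions are the fluoride-promoted, erythro-selective addition of 2-silyloxyfurans to aldehydes, the amine-salt/Hantzsch ester reduction of enals and the citronellal-to-isopulegol ene cyclisation, whereas their telescoping into a formal [3+3] annulation with a formyl-substituted silyloxyfuran is new. The cyclohexane ring is closed by the ene stage through a six-membered chair transition state (bond between the aldehyde carbon and the proximal alkene carbon), trans-fused onto the lactone ring that 13 brings in as a furan. C9 is set by Felkin–Anh addition to 7 (the steric and the polar model both lead to 9α-O with ethynyl as the small, electron-poor group) and C8 by the open erythro transition state of the fluoride-promoted addition; C7 is set by amine-mediated equilibration of the α-formyl centre to the trans-4,5-disubstituted lactone, and C5 by the chair in which the new isopropenyl group is equatorial and avoids the axial 9α-oxygen. C6 should form mainly as the equatorial 6α-alcohol (isopulegol sense); this is not relied on, because steps 11 and 12 reset it. The step needs cross- rather than self-addition, which the donor-deactivated formyl group of 13 should secure since it becomes a good enophile only after C8–C9 exists, and γ- rather than α-attack of the furanolate, which formation of the doubly conjugated butenolide should favour.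

Step 11
Reactants: 16 6α-hydroxy-9α-(triethylsilyloxy)-5αH,7αH,8βH-elem-3-en-1-yn-12,8-olide
Product: 17 6-oxo-9α-(triethylsilyloxy)-5αH,7αH,8βH-elem-3-en-1-yn-12,8-olide
Conditions: Dess–Martin periodinane, CH2Cl2, 0 °C
Reagents that add atoms: none
Why: Dess–Martin oxidation under neutral conditions should give the β,γ-unsaturated ketone (isopulegone type) without moving C3=C4 into conjugation; removing the C6 stereocentre makes both C6 epimers from step 10 converge.

Step 12
Reactants: 17 6-oxo-9α-(triethylsilyloxy)-5αH,7αH,8βH-elem-3-en-1-yn-12,8-olide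
Product: 18 6β-hydroxy-9α-(triethylsilyloxy)-5αH,7αH,8βH-elem-3-en-1-yn-12,8-olide
Conditions: LiBH(s-Bu)3, THF, −78 °C; then H2O, −78 °C to rt
Reagents that add atoms: none
Why: Bulky hydride reduction: attack on the locked chair from the equatorial direction (the axial approach is blocked by the 1,3-diaxial C10 methyl group) should give the axial 6β-alcohol, as in the reduction of isopulegone to neoisopulegol; the ketone reacts at −78 °C before the lactone.

Step 13
Reactants: 18 6β-hydroxy-9α-(triethylsilyloxy)-5αH,7αH,8βH-elem-3-en-1-yn-12,8-olide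
Product: 19 6β-hydroxy-9α-(triethylsilyloxy)-5αH,7αH,8βH-elema-1,3-dien-12,8-olide
Conditions: H2 (1 atm), Pd/CaCO3 poisoned with Pb(OAc)2, quinoline, EtOAc, rt
Reagents that add atoms: none
Why: Lindlar semihydrogenation converts the terminal alkyne into the C1=C2 vinyl group while the 1,1-disubstituted alkene is left.

Step 14
Reactants: 19 6β-hydroxy-9α-(triethylsilyloxy)-5αH,7αH,8βH-elema-1,3-dien-12,8-olide
Product: 22 6β-hydroxy-9α-(triethylsilyloxy)-5αH,7αH,8βH-elema-1,3,11(13)-trien-12,8-olide, via Mannich base 20 (not isolated), via ammonium iodide 21 (not isolated)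
Conditions: LiN(i-Pr)2 (2.5 equiv), THF, −78 °C; Me2N=CH2 I, −78 to −40 °C, then H2O; then MeI, MeOH, rt; then NaHCO3 (aq), CH2Cl2, rt
Reagents that add atoms: dimethylmethyleneiminium iodide (Eschenmoser's salt) C[N+](C)=C.[I-]
Why: α-Methylenation of the γ-lactone by enolate Mannich reaction, N-methylation and elimination; excess base turns the lactone at once into its enolate, which the C6 alkoxide cannot attack, so acyl migration to O6 should be suppressed.

Step 15
Reactants: 22 6β-hydroxy-9α-(triethylsilyloxy)-5αH,7αH,8βH-elema-1,3,11(13)-trien-12,8-olide, 23 angelic acid [(Z)-2-methylbut-2-enoic acid]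
Product: 24 6β-angeloyloxy-9α-(triethylsilyloxy)-5αH,7αH,8βH-elema-1,3,11(13)-trien-12,8-olide
Conditions: 2,4,6-Cl3C6H2COCl, Et3N, toluene, rt; then 22, toluene, 80 °C
Reagents that add atoms: none
Why: Yamaguchi-type esterification through the mixed anhydride, run without a nucleophilic catalyst, should acylate the hindered axial alcohol while keeping the Z geometry of the angeloyl group.

Step 16
Reactants: 24 6β-angeloyloxy-9α-(triethylsilyloxy)-5αH,7αH,8βH-elema-1,3,11(13)-trien-12,8-olide
Product: 26 6β-angeloyloxy-15-oxo-9α-(triethylsilyloxy)-5αH,7αH,8βH-elema-1,3,11(13)-trien-12,8-olide, via allylic alcohol 25 (not isolated)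
Conditions: SeO2 (cat.), t-BuOOH, CH2Cl2, rt; then Dess–Martin periodinane, CH2Cl2, rt
Reagents that add atoms: tert-butyl hydroperoxide CC(C)(C)OO
Why: Selenium dioxide allylic oxidation (ene reaction then [2,3]-shift) should attack the only electron-rich alkene that bears allylic hydrogens, at its methyl group in preference to the hindered C5–H methine, and the Dess–Martin reagent brings the allylic alcohol portion to the enal.

Step 17
Reactants: 26 6β-angeloyloxy-15-oxo-9α-(triethylsilyloxy)-5αH,7αH,8βH-elema-1,3,11(13)-trien-12,8-olide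
Product: 27 6β-angeloyloxy-9α-hydroxy-15-oxo-5αH,7αH,8βH-elema-1,3,11(13)-trien-12,8-olide (CNP0277836.2)
Conditions: HF·pyridine, pyridine, THF, 0 °C to rt
Reagents that add atoms: none
Why: Buffered fluoride desilylation removes the secondary triethylsilyl ether without touching the angelate, the enal or the α-methylene lactone.

## Compound list

1 | (Z)-3-methylpent-2-en-4-yn-1-ol | C#C/C(C)=C\CO | starting material
2 | [(2S,3R)-3-ethynyl-3-methyloxiran-2-yl]methanol | OC[C@@H]1O[C@]1(C)C#C | intermediate
3 | tert-butyl{[(2S,3R)-3-ethynyl-3-methyloxiran-2-yl]methoxy}dimethylsilane | CC(C)(C)[Si](C)(C)OC[C@@H]1O[C@]1(C)C#C | intermediate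
4 | (2R)-2-{[tert-butyl(dimethyl)silyl]oxymethyl}-2-methylbut-3-ynal | CC(C)(C)[Si](C)(C)OC[C@@](C)(C#C)C=O | intermediate
5 | tert-butyl{[(2R)-2-ethynyl-2,4-dimethylpent-3-en-1-yl]oxy}dimethylsilane | CC(C)(C)[Si](C)(C)OC[C@@](C)(C#C)C=C(C)C | intermediate
6 | (2R)-2-ethynyl-2,4-dimethylpent-3-en-1-ol | OC[C@@](C)(C#C)C=C(C)C | intermediate
7 | (2R)-2-ethynyl-2,4-dimethylpent-3-enal | O=C[C@@](C)(C#C)C=C(C)C | intermediate
8 | 1,3-dihydroxyacetone | OCC(=O)CO | starting material
9 | ethyl (triphenyl-λ5-phosphanylidene)acetate | CCOC(=O)C=P(c1ccccc1)(c1ccccc1)c1ccccc1 | starting material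
10 | ethyl 4-hydroxy-3-(hydroxymethyl)but-2-enoate | CCOC(=O)C=C(CO)CO | intermediate
11 | 4-(hydroxymethyl)furan-2(5H)-one | OCC1=CC(=O)OC1 | intermediate
12 | 5-oxo-2,5-dihydrofuran-3-carbaldehyde | O=CC1=CC(=O)OC1 | intermediate
13 | 5-(triethylsilyloxy)furan-3-carbaldehyde | CC[Si](CC)(CC)Oc1cc(C=O)co1 | intermediate
14 | (2R)-2-[(1S,2R)-2-ethynyl-2,4-dimethyl-1-(triethylsilyloxy)pent-3-en-1-yl]-5-oxo-2,5-dihydrofuran-3-carbaldehyde | C#C[C@@](C)(C=C(C)C)[C@H](O[Si](CC)(CC)CC)[C@@H]1OC(=O)C=C1C=O | intermediate
15 | (2R,3R)-2-[(1S,2R)-2-ethynyl-2,4-dimethyl-1-(triethylsilyloxy)pent-3-en-1-yl]-5-oxooxolane-3-carbaldehyde | C#C[C@@](C)(C=C(C)C)[C@H](O[Si](CC)(CC)CC)[C@@H]1OC(=O)C[C@H]1C=O | intermediate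
16 | 6α-hydroxy-9α-(triethylsilyloxy)-5αH,7αH,8βH-elem-3-en-1-yn-12,8-olide | C#C[C@]1(C)[C@H](O[Si](CC)(CC)CC)[C@@H]2OC(=O)C[C@H]2[C@H](O)[C@H]1C(C)=C | intermediate
17 | 6-oxo-9α-(triethylsilyloxy)-5αH,7αH,8βH-elem-3-en-1-yn-12,8-olide | C#C[C@]1(C)[C@H](O[Si](CC)(CC)CC)[C@@H]2OC(=O)C[C@H]2C(=O)[C@H]1C(C)=C | intermediate
18 | 6β-hydroxy-9α-(triethylsilyloxy)-5αH,7αH,8βH-elem-3-en-1-yn-12,8-olide | C#C[C@]1(C)[C@H](O[Si](CC)(CC)CC)[C@@H]2OC(=O)C[C@H]2[C@@H](O)[C@H]1C(C)=C | intermediate
19 | 6β-hydroxy-9α-(triethylsilyloxy)-5αH,7αH,8βH-elema-1,3-dien-12,8-olide | C=C[C@]1(C)[C@H](O[Si](CC)(CC)CC)[C@@H]2OC(=O)C[C@H]2[C@@H](O)[C@H]1C(C)=C | intermediate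
20 | 13-(dimethylamino)-6β-hydroxy-9α-(triethylsilyloxy)-5αH,7αH,8βH-elema-1,3-dien-12,8-olide (C11 epimers) | C=C[C@]1(C)[C@H](O[Si](CC)(CC)CC)[C@@H]2OC(=O)C(CN(C)C)[C@H]2[C@@H](O)[C@H]1C(C)=C | intermediate
21 | N-methyl quaternary ammonium iodide of 20 | C=C[C@]1(C)[C@H](O[Si](CC)(CC)CC)[C@@H]2OC(=O)C(C[N+](C)(C)C)[C@H]2[C@@H](O)[C@H]1C(C)=C.[I-] | intermediate
22 | 6β-hydroxy-9α-(triethylsilyloxy)-5αH,7αH,8βH-elema-1,3,11(13)-trien-12,8-olide | C=C[C@]1(C)[C@H](O[Si](CC)(CC)CC)[C@@H]2OC(=O)C(=C)[C@H]2[C@@H](O)[C@H]1C(C)=C | intermediate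
23 | angelic acid, (Z)-2-methylbut-2-enoic acid | C/C=C(/C)C(=O)O | starting material
24 | 6β-angeloyloxy-9α-(triethylsilyloxy)-5αH,7αH,8βH-elema-1,3,11(13)-trien-12,8-olide | C=C[C@]1(C)[C@H](O[Si](CC)(CC)CC)[C@@H]2OC(=O)C(=C)[C@H]2[C@@H](OC(=O)/C(C)=C\C)[C@H]1C(C)=C | intermediate
25 | 6β-angeloyloxy-15-hydroxy-9α-(triethylsilyloxy)-5αH,7αH,8βH-elema-1,3,11(13)-trien-12,8-olide | C=C[C@]1(C)[C@H](O[Si](CC)(CC)CC)[C@@H]2OC(=O)C(=C)[C@H]2[C@@H](OC(=O)/C(C)=C\C)[C@H]1C(=C)CO | intermediate
26 | 6β-angeloyloxy-15-oxo-9α-(triethylsilyloxy)-5αH,7αH,8βH-elema-1,3,11(13)-trien-12,8-olide | C=C[C@]1(C)[C@H](O[Si](CC)(CC)CC)[C@@H]2OC(=O)C(=C)[C@H]2[C@@H](OC(=O)/C(C)=C\C)[C@H]1C(=C)C=O | intermediate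
27 | 6β-angeloyloxy-9α-hydroxy-15-oxo-5αH,7αH,8βH-elema-1,3,11(13)-trien-12,8-olide (CNP0277836.2) | C=C[C@]1(C)[C@H](O)[C@@H]2OC(=O)C(=C)[C@H]2[C@@H](OC(=O)/C(C)=C\C)[C@H]1C(=C)C=O | target

## Step count and risks

Total step count: 17. Longest linear sequence: 14 steps (steps 1–6, then 10–17); the furan branch (steps 7–9) joins at step 10.

Steps most likely to fail:

1. Step 10 (key step, proposed new method). What may go wrong: loss of the C8/C9 erythro relationship by deprotonation and reprotonation at the acidic C8–H while the formylbutenolide stage is present, self-condensation of the formyl furan, and interference between the three reagent sets in one flask. Fallback (known chemistry; the two bonds are then made in separate steps): it sets out from 7. Commercial furan-2(5H)-one is silylated (Et3SiOTf, Et3N) to 2-(triethylsilyloxy)furan F1. Fluoride-catalysed (Bu4N[Ph3SiF2]) vinylogous Mukaiyama aldol addition of F1 to 7 should give, with silyl transfer, the erythro butenolide F2, whose C8–H is not unusually acidic. DBU-mediated conjugate addition of nitromethane, which on 5-substituted butenolides takes place anti to the C5 substituent, should give the trans nitromethyl lactone F3. A reductive Nef reaction (TiCl3, NH4OAc buffer, aqueous THF) unmasks the aldehyde 15, which is isolated and cyclised with Me2AlCl to 16, where the fallback comes back to the route.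

2. Step 15. What may go wrong: slow acylation of the axial 6β-hydroxyl (syn-axial to the C10 methyl group) and Z to E isomerisation of the angeloyl unit under forcing conditions. Fallback: it sets out from 20, which is isolated after the first stage of step 14. Acylation with 2-[bis(2,2,2-trifluoroethoxy)phosphoryl]propanoic acid and dicyclohexylcarbodiimide (the acid reacts through a phosphonoketene that acylates hindered alcohols) should give the phosphonate ester F4. Still–Gennari olefination with acetaldehyde (KN(SiMe3)2, 18-crown-6, THF, −78 °C) builds the Z-configured 2-methylbut-2-enoate on the oxygen and should give the angelate Mannich base F5, the amine keeping the future methylene lactone masked as a non-acceptor. MeI then gives the ammonium iodide F6, and NaHCO3 eliminates trimethylamine to give 24, where the fallback comes back to the route.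

3. Step 16. What may go wrong: poor site selectivity of the allylic oxidation (attack at the C5–H methine, at C7–H next to the methylene lactone or at the angelate methyl groups) and over-oxidation. Fallback: it sets out from 24. Dye-sensitised photooxygenation (O2, visible light, tetraphenylporphyrin, CH2Cl2, 0 °C; Schenck ene reaction of singlet oxygen, which should react only with the electron-rich 1,1-disubstituted alkene) gives the allylic hydroperoxide F7. PPh3 reduces it to the allylic alcohol 25, and Dess–Martin oxidation gives 26, where the fallback comes back to the route.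

Further compounds
F1 | step 10 | 2-(triethylsilyloxy)furan | CC[Si](CC)(CC)Oc1ccco1
F2 | step 10 | (5R)-5-[(1S,2R)-2-ethynyl-2,4-dimethyl-1-(triethylsilyloxy)pent-3-en-1-yl]furan-2(5H)-one | C#C[C@@](C)(C=C(C)C)[C@H](O[Si](CC)(CC)CC)[C@@H]1OC(=O)C=C1
F3 | step 10 | (4S,5R)-5-[(1S,2R)-2-ethynyl-2,4-dimethyl-1-(triethylsilyloxy)pent-3-en-1-yl]-4-(nitromethyl)oxolan-2-one | C#C[C@@](C)(C=C(C)C)[C@H](O[Si](CC)(CC)CC)[C@@H]1OC(=O)C[C@H]1C[N+](=O)[O-]
F4 | step 15 | 6β-{2-[bis(2,2,2-trifluoroethoxy)phosphoryl]propanoyloxy}-13-(dimethylamino)-9α-(triethylsilyloxy)-5αH,7αH,8βH-elema-1,3-dien-12,8-olide | C=C[C@]1(C)[C@H](O[Si](CC)(CC)CC)[C@@H]2OC(=O)C(CN(C)C)[C@H]2[C@@H](OC(=O)C(C)P(=O)(OCC(F)(F)F)OCC(F)(F)F)[C@H]1C(C)=C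
F5 | step 15 | 6β-angeloyloxy-13-(dimethylamino)-9α-(triethylsilyloxy)-5αH,7αH,8βH-elema-1,3-dien-12,8-olide | C=C[C@]1(C)[C@H](O[Si](CC)(CC)CC)[C@@H]2OC(=O)C(CN(C)C)[C@H]2[C@@H](OC(=O)/C(C)=C\C)[C@H]1C(C)=C
F6 | step 15 | N-methyl quaternary ammonium iodide of F5 | C=C[C@]1(C)[C@H](O[Si](CC)(CC)CC)[C@@H]2OC(=O)C(C[N+](C)(C)C)[C@H]2[C@@H](OC(=O)/C(C)=C\C)[C@H]1C(C)=C.[I-]
F7 | step 16 | 6β-angeloyloxy-15-hydroperoxy-9α-(triethylsilyloxy)-5αH,7αH,8βH-elema-1,3,11(13)-trien-12,8-olide | C=C[C@]1(C)[C@H](O[Si](CC)(CC)CC)[C@@H]2OC(=O)C(=C)[C@H]2[C@@H](OC(=O)/C(C)=C\C)[C@H]1C(=C)COO
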